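**Retrosynthetic overview**
- The target is opened at the C3 hemiketal to a (Z)-enone with a ketal-protected C10/C14 diol. The ten-membered ring is then cut at C3–C4 (alkenyl iodide plus aldehyde, Nozaki–Hiyama–Kishi), and the exocyclic C11=C13 bond is traced to a C11 phosphonate (Horner–Wadsworth–Emmons).
- The strategy rests on the cis γ-lactone ring O–C6–C7–C11–C12, in which C7 carries C11 anti to the oxygens on C6 and C8. This is the signature of an anti opening of a trans C7–C8 epoxide at C7 by an enolate tethered through the C6 ester.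
- The threo epoxy phosphonoacetate comes from an erythro epoxy alcohol (Sharpless epoxidation of a C6 dienol, then Mitsunobu inversion at C6).
- The dienol comes from (Z)-3-iodobut-2-enal and an (E)-alkenylzinc. The alkenylzinc is made from an alkyne whose quaternary C10 is set by Sharpless epoxidation of a 2-substituted allyl alcohol and acetylide opening.
- Ring order: dioxolane (protection), C7–C8 epoxide, γ-lactone, ten-membered carbocycle, oxolane hemiketal.

Key step: step 10

Remark: germacrane numbering is used (C1–C10 ring carbons, C11–C13 lactone carbons, C14 on C10, C15 on C4); TBS = tert-butyldimethylsilyl; the C3 hemiketal configuration is taken to be fixed by C10, because the oxygen bridge can span the ten-membered ring only with C4 and C9 cis on the oxolane.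

**Route**

Step 1
Reactants: 1 but-2-yn-1-ol
Product: 3 (Z)-3-iodobut-2-en-1-ol, via cyclic alkenylalanate 2 (not isolated)
Conditions: NaAlH2(OCH2CH2OMe)2 (Red-Al), THF, 0 °C to rt; then I2, −78 °C to 0 °C
Reagents that add atoms: iodine, II
Why: Hydroxyl-directed trans-hydroalumination of the propargylic alcohol places aluminium on C4 in a five-membered alanate, and iododealumination with retention should give the (Z)-iodoalkene with iodine cis to the CH2OH carbon (C6).

Step 2
Reactants: 3 (Z)-3-iodobut-2-en-1-ol
Product: 4 (Z)-3-iodobut-2-enal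
Conditions: MnO2, CH2Cl2, rt
Reagents that add atoms: none
Why: Heterogeneous MnO2 oxidation of an allylic alcohol is neutral and should leave the (Z)-geometry and the C–I bond untouched, provided the aldehyde is used without storage.

Step 3
Reactants: 5 (3-bromopropoxy)(tert-butyl)dimethylsilane, 6 prop-2-yn-1-ol
Product: 9 2-[3-(TBS-oxy)propyl]prop-2-en-1-ol, via Grignard reagent 7 (not isolated), via alkenylmagnesium adduct 8 (not isolated)
Conditions: 5, Mg, THF, rt; 6, EtMgBr, THF/toluene, 0 °C; combine, CuI (10 mol %), −10 °C to rt; aq. NH4Cl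
Reagents that add atoms: none
Why: Copper-catalysed anti-carbomagnesiation of the magnesium alkoxide of propargyl alcohol delivers the alkyl group to the inner alkyne carbon (the future C10) through a chelated alkenylmagnesium species, and protonation should give the 2-substituted allyl alcohol with the silyl ether intact.

Step 4
Reactants: 9 2-[3-(TBS-oxy)propyl]prop-2-en-1-ol
Product: 10 (S)-{2-[3-(TBS-oxy)propyl]oxiran-2-yl}methanol
Conditions: Ti(OiPr)4 (cat.), L-(+)-diethyl tartrate (cat.), t-BuOOH, 4 Å MS, CH2Cl2, −20 °C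
Reagents that add atoms: tert-butyl hydroperoxide, CC(C)(C)OO
Why: Catalytic Sharpless asymmetric epoxidation of a 2-substituted allylic alcohol is reagent-controlled, and the L-(+)-tartrate ligand should deliver oxygen to the alkene face that gives the (S)-epoxide, which fixes the quaternary carbon C10.

Step 5
Reactants: 10 (S)-{2-[3-(TBS-oxy)propyl]oxiran-2-yl}methanol
Product: 11 (R)-2-[3-(TBS-oxy)propyl]pent-4-yne-1,2-diol
Conditions: HC≡CLi·H2NCH2CH2NH2 (3 equiv), DMSO, rt; aq. NH4Cl
Reagents that add atoms: lithium acetylide–ethylenediamine complex, [Li]C#C.NCCN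
Why: SN2 opening of the 2,2-disubstituted epoxide by acetylide occurs at the unsubstituted CH2 carbon (C9) and leaves C10 untouched, and a Payne rearrangement of the alkoxide would be degenerate and return the same enantiomer, so no erosion is expected.

Step 6
Reactants: 11 (R)-2-[3-(TBS-oxy)propyl]pent-4-yne-1,2-diol
Product: 12 (R)-2,2-dimethyl-4-(prop-2-yn-1-yl)-4-[3-(TBS-oxy)propyl]-1,3-dioxolane
Conditions: Me2C(OMe)2, PPTS (cat.), CH2Cl2, rt
Reagents that add atoms: 2,2-dimethoxypropane, COC(C)(C)OC
Why: Acid-catalysed transketalisation closes the five-membered dioxolane on the C10/C14 diol under conditions mild enough for the primary silyl ether and the terminal alkyne.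

Step 7
Reactants: 12 (R)-2,2-dimethyl-4-(prop-2-yn-1-yl)-4-[3-(TBS-oxy)propyl]-1,3-dioxolane, 4 (Z)-3-iodobut-2-enal
Product: 15 (2Z,5E)-2-iodo-7-[(4R)-dioxolan-4-yl]hepta-2,5-dien-4-ol as both C6 epimers, via alkenylzirconocene chloride 13 (not isolated), via alkenyl(methyl)zinc 14 (not isolated)
Conditions: Cp2Zr(H)Cl, CH2Cl2, rt; Me2Zn, −65 °C; then 4, 0 °C; aq. NH4Cl
Reagents that add atoms: none
Why: syn-Hydrozirconation of the terminal alkyne puts zirconium on C7 with (E)-geometry, transmetalation to zinc gives an alkenylzinc that adds 1,2 to the enal without touching the alkenyl iodide, and, C10 being too remote to bias the addition, both C6 epimers should form.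

Step 8
Reactants: 15 dienol as both C6 epimers
Product: 16 erythro (6R,7R,8R,10R)-7,8-epoxy-6-ol
Conditions: Ti(OiPr)4, D-(−)-diisopropyl tartrate, t-BuOOH (0.55 equiv), 4 Å MS, CH2Cl2, −20 °C
Reagents that add atoms: tert-butyl hydroperoxide, CC(C)(C)OO
Why: Sharpless epoxidation in its kinetic-resolution mode is reagent-controlled, so with the D-(−)-tartrate only the (6S)-epimer should be epoxidised at a useful rate, on the (E)-C7=C8 bond and on the face that gives the erythro (7R,8R)-epoxy alcohol, while the (6R)-epimer and the hindered, electron-poor iodoalkene stay behind and are removed by chromatography, at most half of 15 being convertible.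

Step 9
Reactants: 16 erythro (6R,7R,8R,10R)-7,8-epoxy-6-ol, 17 2-(diethoxyphosphoryl)acetic acid
Product: 18 threo (6S,7S,8R,10R) C6 diethylphosphonoacetate of the trans C7–C8 epoxide
Conditions: PPh3, DIAD, THF, 0 °C to rt
Reagents that add atoms: none
Why: Mitsunobu esterification with the acidic phosphonoacetic acid displaces the activated C6 oxygen by SN2 with inversion, which turns the erythro alcohol into the threo ester needed for a cis lactone, the iodine and methyl on C4 hindering the SN2′ pathway.

Step 10
Reactants: 18 threo C6 diethylphosphonoacetate of the trans C7–C8 epoxide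
Product: 21 (6R,7R,8R,10R) alpha-(diethoxyphosphoryl) gamma-lactone with free C8 hydroxyl as C11 epimers, via sodium enolate 19 (not isolated), via sodium lactone salt 20 (not isolated)
Conditions: NaH (1.1 equiv), THF, 0 °C to 40 °C; then AcOH, −20 °C
Reagents that add atoms: none
Why: NaH removes the C11 proton flanked by the phosphoryl and ester groups, and the sodium enolate 19 attacks the nearer epoxide carbon C7 from the side opposite its C–O bond, which forms C7–C11, closes the five-membered lactone ring O–C6–C7–C11–C12 and releases the C8 oxygen. The closest known reaction type is the alkylation of malonate or phosphonoacetate enolates by epoxides to alpha-substituted gamma-lactones, here run within one molecule as in epoxy-nitrile cyclisations. The ring closes in the 5-exo-tet mode, whereas attack at C8 would be a 6-endo closure with a poorer trajectory. The new stereocentre C7 is set by stereospecific inversion: because the epoxide is trans and the C6 ester is threo to it, C5 and C8 should end up cis on the lactone with C11 anti to the C8 oxygen, as in the target, while the C11 configuration is immaterial since the later olefination removes it. The step needs C7 regioselectivity, secured by the tether length and exo geometry, and it needs the lactone to stay on O6, which the substrate secures because the C8 alkoxide is quenched at once by the acidic C11–H of the product to give the stabilised salt 20, protonated with AcOH in the cold.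

Step 11
Reactants: 21 alpha-phosphono lactone with free C8 hydroxyl, 22 (R)-2-methylbutanoic acid
Product: 23 C8 (R)-2-methylbutanoate of the alpha-phosphono lactone
Conditions: DCC, DMAP (cat.), CH2Cl2, 0 °C to rt
Reagents that add atoms: none
Why: Steglich esterification acylates the only free hydroxyl (C8) under near-neutral conditions that should neither epimerise the alpha-stereocentre of the acid nor open the lactone, and it locks O8 against acyl migration.

Step 12
Reactants: 23 C8 (R)-2-methylbutanoate of the alpha-phosphono lactone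
Product: 24 alpha-methylene lactone with (Z)-iodoalkene, C8 ester, dioxolane and TBS ether
Conditions: 37% aq. HCHO, K2CO3, THF, 0 °C to rt
Reagents that add atoms: formaldehyde, C=O
Why: Horner–Wadsworth–Emmons olefination of the alpha-phosphono lactone with formaldehyde installs the exocyclic C11=C13 bond, removes the C11 stereocentre and needs only carbonate base, which the two esters should tolerate.

Step 13
Reactants: 24 alpha-methylene lactone TBS ether
Product: 25 primary C3 alcohol
Conditions: HF·pyridine, pyridine, THF, 0 °C to rt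
Reagents that add atoms: none
Why: Buffered fluoride desilylation cleaves the primary silyl ether selectively, since the isopropylidene ketal, the esters and the alkenyl iodide are stable to HF·pyridine in excess pyridine.

Step 14
Reactants: 25 primary C3 alcohol
Product: 26 C3 aldehyde
Conditions: Dess–Martin periodinane, CH2Cl2, rt
Reagents that add atoms: none
Why: Dess–Martin oxidation converts the primary alcohol into the C3 aldehyde under non-basic conditions that should spare the methylene lactone and the alkenyl iodide.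

Step 15
Reactants: 26 C3 aldehyde
Product: 28 ten-membered (4Z)-allylic alcohol as C3 epimers, via alkenylchromium dichloride 27 (not isolated)
Conditions: CrCl2 (10 equiv), NiCl2 (0.1 equiv), DMSO, rt, slow addition to high dilution
Reagents that add atoms: none
Why: In the Nozaki–Hiyama–Kishi reaction the nickel catalyst from NiCl2 activates the C4–I bond and hands the alkenyl group to chromium with retention of the (Z)-geometry, and chemoselective addition of this alkenylchromium to the C3 aldehyde should close the ten-membered ring, the C3 epimers being of no consequence because C3 is oxidised next.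

Step 16
Reactants: 28 ten-membered allylic alcohol
Product: 29 ten-membered (4Z)-enone (6S,7R,8R,10R)
Conditions: Dess–Martin periodinane, CH2Cl2, 0 °C to rt
Reagents that add atoms: none
Why: Dess–Martin oxidation of the allylic alcohol merges both C3 epimers into the (Z)-enone without base, so that neither the lactone-bearing C6 nor the alkene geometry is put at risk.

Step 17
Reactants: 29 ten-membered (4Z)-enone
Product: 31 target hemiketal CNP0328225.2, via keto diol 30 (not isolated)
Conditions: AcOH/H2O/THF (3:1:1), 40 °C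
Reagents that add atoms: none
Why: Acid-catalysed ketal hydrolysis (the oxygen of water leaving in acetone) frees the C10 and C14 hydroxyls, and the tertiary C10–OH should add across the ring to the C3 ketone under thermodynamic control to give the five-membered hemiketal, whose (3S) configuration is dictated by C10 because the bridge requires C4 and C9 cis on the oxolane.

**Compound list**

1 | but-2-yn-1-ol | CC#CCO | starting material
2 | sodium cyclic (Z)-alkenylalanate, ring O–Al–C4(CH3)=C5–C6H2 with two 2-methoxyethoxy groups on Al | CC1=CCO[Al-]1(OCCOC)OCCOC.[Na+] | intermediate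
3 | (Z)-3-iodobut-2-en-1-ol | C/C(I)=C/CO | intermediate
4 | (Z)-3-iodobut-2-enal | C/C(I)=C/C=O | intermediate
5 | (3-bromopropoxy)(tert-butyl)dimethylsilane | CC(C)(C)[Si](C)(C)OCCCBr | starting material
6 | prop-2-yn-1-ol (propargyl alcohol) | C#CCO | starting material
7 | [3-(TBS-oxy)propyl]magnesium bromide | CC(C)(C)[Si](C)(C)OCCC[Mg]Br | intermediate
8 | bromomagnesium (Z)-3-(bromomagnesio)-2-[3-(TBS-oxy)propyl]prop-2-en-1-olate | Br[Mg]/C=C(/CCCO[Si](C)(C)C(C)(C)C)CO[Mg]Br | intermediate
9 | 2-[3-(TBS-oxy)propyl]prop-2-en-1-ol | C=C(CO)CCCO[Si](C)(C)C(C)(C)C | intermediate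
10 | (S)-{2-[3-(TBS-oxy)propyl]oxiran-2-yl}methanol | OC[C@@]1(CCCO[Si](C)(C)C(C)(C)C)CO1 | intermediate
11 | (R)-2-[3-(TBS-oxy)propyl]pent-4-yne-1,2-diol | C#CC[C@](O)(CCCO[Si](C)(C)C(C)(C)C)CO | intermediate
12 | (R)-2,2-dimethyl-4-(prop-2-yn-1-yl)-4-[3-(TBS-oxy)propyl]-1,3-dioxolane | C#CC[C@]1(CCCO[Si](C)(C)C(C)(C)C)COC(C)(C)O1 | intermediate
13 | (E)-alkenylzirconocene chloride from 12, Zr on C7 | Cl[Zr](/C=C/C[C@]1(CCCO[Si](C)(C)C(C)(C)C)COC(C)(C)O1)(C1C=CC=C1)C1C=CC=C1 | intermediate
14 | (E)-alkenyl(methyl)zinc, Zn on C7 | C[Zn]/C=C/C[C@]1(CCCO[Si](C)(C)C(C)(C)C)COC(C)(C)O1 | intermediate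
15 | (2Z,5E)-7-{(4R)-2,2-dimethyl-4-[3-(TBS-oxy)propyl]-1,3-dioxolan-4-yl}-2-iodohepta-2,5-dien-4-ol, both epimers at the carbinol carbon C6 | OC(/C=C(/C)I)/C=C/C[C@]1(CCCO[Si](C)(C)C(C)(C)C)COC(C)(C)O1 | intermediate
16 | (1R,2Z)-1-[(2R,3R)-3-({(4R)-2,2-dimethyl-4-[3-(TBS-oxy)propyl]-1,3-dioxolan-4-yl}methyl)oxiran-2-yl]-3-iodobut-2-en-1-ol (erythro; 6R,7R,8R,10R) | O[C@H](/C=C(/C)I)[C@H]1O[C@@H]1C[C@]2(CCCO[Si](C)(C)C(C)(C)C)COC(C)(C)O2 | intermediate
17 | 2-(diethoxyphosphoryl)acetic acid | CCOP(=O)(OCC)CC(=O)O | starting material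
18 | (1S,2Z)-1-[(2S,3R)-3-({(4R)-2,2-dimethyl-4-[3-(TBS-oxy)propyl]-1,3-dioxolan-4-yl}methyl)oxiran-2-yl]-3-iodobut-2-en-1-yl 2-(diethoxyphosphoryl)acetate (threo; key-step precursor) | CCOP(=O)(OCC)CC(=O)O[C@@H](/C=C(/C)I)[C@H]1O[C@@H]1C[C@]2(CCCO[Si](C)(C)C(C)(C)C)COC(C)(C)O2 | intermediate
19 | sodium enolate of 18, carbanion at C11 | CCOP(=O)(OCC)[CH-]C(=O)O[C@@H](/C=C(/C)I)[C@H]1O[C@@H]1C[C@]2(CCCO[Si](C)(C)C(C)(C)C)COC(C)(C)O2.[Na+] | intermediate
20 | sodium salt of lactone 21, phosphonate-stabilised carbanion at C11, free C8 hydroxyl | CCOP(=O)(OCC)[C-]1C(=O)O[C@@H](/C=C(/C)I)[C@H]1[C@H](O)C[C@]2(CCCO[Si](C)(C)C(C)(C)C)COC(C)(C)O2.[Na+] | intermediate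
21 | diethyl {(4R,5R)-4-[(1R)-2-{(4R)-2,2-dimethyl-4-[3-(TBS-oxy)propyl]-1,3-dioxolan-4-yl}-1-hydroxyethyl]-5-[(Z)-2-iodoprop-1-en-1-yl]-2-oxooxolan-3-yl}phosphonate, C11 epimers (key-step product) | CCOP(=O)(OCC)C1C(=O)O[C@@H](/C=C(/C)I)[C@H]1[C@H](O)C[C@]2(CCCO[Si](C)(C)C(C)(C)C)COC(C)(C)O2 | intermediate
22 | (R)-2-methylbutanoic acid | CC[C@@H](C)C(=O)O | starting material
23 | C8 (R)-2-methylbutanoate of 21 (6R,7R,8R,10R; C11 epimers) | CCOP(=O)(OCC)C1C(=O)O[C@@H](/C=C(/C)I)[C@H]1[C@H](OC(=O)[C@H](C)CC)C[C@]2(CCCO[Si](C)(C)C(C)(C)C)COC(C)(C)O2 | intermediate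
24 | alpha-methylene gamma-lactone (6R,7R,8R,10R) with (Z)-2-iodopropenyl on C6, C8 (R)-2-methylbutanoate, C10/C14 acetonide and C3 TBS ether | C=C1C(=O)O[C@@H](/C=C(/C)I)[C@H]1[C@H](OC(=O)[C@H](C)CC)C[C@]2(CCCO[Si](C)(C)C(C)(C)C)COC(C)(C)O2 | intermediate
25 | primary C3 alcohol from 24 | C=C1C(=O)O[C@@H](/C=C(/C)I)[C@H]1[C@H](OC(=O)[C@H](C)CC)C[C@]2(CCCO)COC(C)(C)O2 | intermediate
26 | C3 aldehyde | C=C1C(=O)O[C@@H](/C=C(/C)I)[C@H]1[C@H](OC(=O)[C@H](C)CC)C[C@]2(CCC=O)COC(C)(C)O2 | intermediate
27 | (Z)-alkenylchromium dichloride, trivalent chromium on C4 | C=C1C(=O)O[C@@H](/C=C(/C)[Cr](Cl)Cl)[C@H]1[C@H](OC(=O)[C@H](C)CC)C[C@]2(CCC=O)COC(C)(C)O2 | intermediate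
28 | ten-membered (4Z)-allylic alcohol (6S,7R,8R,10R), both C3 epimers, cis-fused methylene lactone, C8 ester, C10/C14 acetonide | C=C1C(=O)O[C@H]2/C=C(/C)C(O)CC[C@]3(COC(C)(C)O3)C[C@@H](OC(=O)[C@H](C)CC)[C@@H]12 | intermediate
29 | ten-membered (4Z)-en-3-one (6S,7R,8R,10R) | C=C1C(=O)O[C@H]2/C=C(/C)C(=O)CC[C@]3(COC(C)(C)O3)C[C@@H](OC(=O)[C@H](C)CC)[C@@H]12 | intermediate
30 | 3-keto-10,14-diol | C=C1C(=O)O[C@H]2/C=C(/C)C(=O)CC[C@](O)(CO)C[C@@H](OC(=O)[C@H](C)CC)[C@@H]12 | intermediate
31 | CNP0328225.2, (3S,6S,7R,8R,10R,4Z) 3,10-epoxy hemiketal with C8 (R)-2-methylbutanoate | C=C1C(=O)O[C@H]2/C=C(/C)[C@]3(O)CC[C@](CO)(C[C@@H](OC(=O)[C@H](C)CC)[C@@H]12)O3 | target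

**Step count**

Total steps: 17. Longest linear sequence: 15 steps (steps 3 to 17, from 5 and 6); steps 1 and 2 make the second fragment.

**Steps most likely to fail**

1. Step 10. C-alkylation by the doubly stabilised, chelated enolate may be slow, so that closure at C8 to a six-membered lactone, O-alkylation or acyl migration to O8 compete. The fallback sets out from 16 and returns at 25. Mitsunobu esterification of 16 with 3-oxo-3-[2-(trimethylsilyl)ethoxy]propanoic acid (PPh3, DIAD) would give the threo mixed malonate F1. Its sodium enolate (NaH, THF) is the classical, less hindered carbon nucleophile for epoxides and keeps the acidic C11–H that protects the lactone, so it should close the same ring to the alpha-[2-(trimethylsilyl)ethoxycarbonyl] hydroxy lactone F2. Acylation with 22 (DCC, DMAP) would give the C8 ester F3. Bu4NF in THF would remove both silicon groups to give the alpha-carboxy lactone alcohol F4. A decarboxylative Mannich methylenation (aq. HCHO, Et2NH, AcOH/NaOAc) would then bring in C13 and give 25.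

2. Step 15. Ten-membered ring closure may lose to intermolecular coupling or to protodeiodination, and divalent chromium may attack the methylene lactone. The fallback sets out from 26 and returns at 29, closing the same C3–C4 bond by an acylative Stille coupling. Pinnick oxidation (NaClO2, NaH2PO4, 2-methylbut-2-ene, t-BuOH/H2O) would give the carboxylic acid F5. Iodine–tin exchange with (Bu3Sn)2 and Pd(PPh3)4 (zerovalent palladium, i-Pr2NEt, toluene, 80 °C) would give the (Z)-alkenylstannane acid F6. 1-Chloro-N,N,2-trimethylprop-1-en-1-amine in CH2Cl2 would convert it under neutral conditions into the acid chloride F7. Slow addition of F7 to Pd2(dba)3 and tri(2-furyl)phosphine in toluene should give enone 29 directly.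

3. Step 9. The activated C6 oxygen is allylic and next to an epoxide, so ionisation, elimination or participation of the epoxide oxygen may erode the inversion. The fallback sets out from the (6R)-epimer of 15 that step 8 leaves unreacted and returns at 18, so that no substitution at C6 is needed. Shi epoxidation (D-fructose-derived ketone, KHSO5, K2CO3 buffer, MeCN/dimethoxymethane/H2O, 0 °C) is reagent-controlled and should deliver oxygen to the same face of the (E)-C7=C8 bond as the D-tartrate system, giving the threo epoxy alcohol F8, the C6 epimer of 16. Steglich esterification of F8 with 17 (DCC, DMAP) would then give 18 with retention at C6.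

**Further compounds**

F1 | step 10 | threo C6 [2-(trimethylsilyl)ethyl] malonate of the trans C7–C8 epoxide | C[Si](C)(C)CCOC(=O)CC(=O)O[C@@H](/C=C(/C)I)[C@H]1O[C@@H]1C[C@]2(CCCO[Si](C)(C)C(C)(C)C)COC(C)(C)O2
F2 | step 10 | alpha-[2-(trimethylsilyl)ethoxycarbonyl] gamma-lactone with free C8 hydroxyl, C11 epimers | C[Si](C)(C)CCOC(=O)C1C(=O)O[C@@H](/C=C(/C)I)[C@H]1[C@H](O)C[C@]2(CCCO[Si](C)(C)C(C)(C)C)COC(C)(C)O2
F3 | step 10 | C8 (R)-2-methylbutanoate of F2 | C[Si](C)(C)CCOC(=O)C1C(=O)O[C@@H](/C=C(/C)I)[C@H]1[C@H](OC(=O)[C@H](C)CC)C[C@]2(CCCO[Si](C)(C)C(C)(C)C)COC(C)(C)O2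
F4 | step 10 | alpha-carboxy gamma-lactone with C8 ester and free C3 alcohol | OC(=O)C1C(=O)O[C@@H](/C=C(/C)I)[C@H]1[C@H](OC(=O)[C@H](C)CC)C[C@]2(CCCO)COC(C)(C)O2
F5 | step 15 | C3 carboxylic acid with (Z)-alkenyl iodide | C=C1C(=O)O[C@@H](/C=C(/C)I)[C@H]1[C@H](OC(=O)[C@H](C)CC)C[C@]2(CCC(=O)O)COC(C)(C)O2
F6 | step 15 | C3 carboxylic acid with (Z)-C4 tributylstannyl alkene | C=C1C(=O)O[C@@H](/C=C(/C)[Sn](CCCC)(CCCC)CCCC)[C@H]1[C@H](OC(=O)[C@H](C)CC)C[C@]2(CCC(=O)O)COC(C)(C)O2
F7 | step 15 | C3 acid chloride with (Z)-C4 tributylstannyl alkene | C=C1C(=O)O[C@@H](/C=C(/C)[Sn](CCCC)(CCCC)CCCC)[C@H]1[C@H](OC(=O)[C@H](C)CC)C[C@]2(CCC(=O)Cl)COC(C)(C)O2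
F8 | step 9 | threo (6S,7R,8R,10R)-7,8-epoxy-6-ol, C6 epimer of 16 | O[C@@H](/C=C(/C)I)[C@H]1O[C@@H]1C[C@]2(CCCO[Si](C)(C)C(C)(C)C)COC(C)(C)O2
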